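**Retrosynthetic overview**
1. Numbering (prostanoid): C1 ester carbon, C5=C6 and C14=C15 the two cis alkenes, C7 acetoxy carbon, ring C8–C12 (C9 carbonyl, C10 iodine-bearing, C12 carbinol), C13–C20 octenyl chain. Endgame, all after the key union: α-iodination at C10, oxidation at C9, silyl-to-acetyl exchange at C7.
2. Key disconnection C12–C13: a (Z)-oct-2-enylcerium reagent (C13–C20) adds 1,2 to a C1–C12 cyclopentenone that already carries C7, C8 and C9. This is a convergent union at the fully substituted carbinol carbon and sets its configuration.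
3. Enabling feature: in the cyclopentene ring C8–C12, C12 is offered as the carbonyl carbon of a cyclopent-2-enone (C12=O conjugated with C10=C11), while C9 is kept one oxidation level lower as an (S)-silyloxy carbon. This avoids the acidic 1,3-dione, lets the C8 branch screen one face of C12=O, and makes C9 the only bought stereocentre; it relays to C8, C7 and C12 and is then erased by oxidation.
4. The cyclopentenone partner comes from a syn-selective titanium aldol of (4S)-4-silyloxycyclopent-2-enone with a cis-enal ester (C7–C8 bond, trans to the silyloxy group). The enal comes from an alkynol ester, the allyl donor from (Z)-octenol.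
5. Ring order: the only ring (C8–C12) is bought with the silyloxycyclopentenone and is neither opened nor formed; no other ring is made.

Key step: step 6

Assumption: methyl 7-hydroxyhept-5-ynoate, (2Z)-oct-2-en-1-ol and (4S)-4-(tert-butyldimethylsilyloxy)cyclopent-2-en-1-one are taken as catalogue compounds. "Syn aldol" means that the C7–O bond and the ring bond C8–C9 lie on the same side of the C12–C8–C7–C6 zigzag.

**Step 1**
Reactants: 1 methyl 7-hydroxyhept-5-ynoate
Product: 2 methyl (5Z)-7-hydroxyhept-5-enoate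
Conditions: H2 (1 atm), Pd/CaCO3 poisoned with Pb(OAc)2, quinoline, EtOAc, 20 °C
Reagents that add atoms: none
Why: Lindlar semihydrogenation delivers H2 syn on the poisoned palladium surface, which should give the cis alkene and stop there, the ester and the free alcohol being inert.

**Step 2**
Reactants: 2 methyl (5Z)-7-hydroxyhept-5-enoate
Product: 3 methyl (5Z)-7-oxohept-5-enoate
Conditions: MnO2 (activated, excess), CH2Cl2, 0 to 20 °C; filtered and used at once
Reagents that add atoms: none
Why: Heterogeneous, neutral MnO2 oxidation is selective for the allylic alcohol and should leave the cis geometry of the enal in place if it is used directly.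

**Step 3**
Reactants: 4 (2Z)-oct-2-en-1-ol
Product: 5 phenyl (2Z)-oct-2-en-1-yl sulfide
Conditions: PhSSPh, PBu3, THF, 0 to 20 °C
Reagents that add atoms: diphenyl disulfide, c1ccccc1SSc1ccccc1
Why: Mitsunobu-type thioetherification (alkoxyphosphonium formation, then SN2 displacement by thiophenolate at the primary allylic carbon) should leave the cis alkene untouched.

**Step 4**
Reactants: 6 (4S)-4-(tert-butyldimethylsilyloxy)cyclopent-2-en-1-one; 3 methyl (5Z)-7-oxohept-5-enoate
Product: 9 methyl (5Z,7S)-7-[(1S,5R)-5-(tert-butyldimethylsilyloxy)-2-oxocyclopent-3-en-1-yl]-7-hydroxyhept-5-enoate, via lithium dienolate 7 (not isolated), via titanium dienolate 8 (not isolated)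
Conditions: LiN(iPr)2, THF, −78 °C; ClTi(OiPr)3, −78 to −40 °C; 3, −78 °C; aq NH4Cl
Reagents that add atoms: none
Why: Kinetic deprotonation at C8 gives cross-conjugated dienolate 7, lithium-to-titanium exchange gives 8, and its aldol addition to 3 forms C7–C8 with the aldehyde entering anti to the adjacent C9 silyloxy group (sets C8, trans) and with the syn simple diastereoselection that triisopropoxytitanium enolates of cyclic ketones are known to show (sets C7), at a temperature where the cis-enal should neither isomerise nor take conjugate addition.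

**Step 5**
Reactants: 9 methyl (5Z,7S)-7-[(1S,5R)-5-(tert-butyldimethylsilyloxy)-2-oxocyclopent-3-en-1-yl]-7-hydroxyhept-5-enoate
Product: 10 methyl (5Z,7S)-7-[(1S,5R)-5-(tert-butyldimethylsilyloxy)-2-oxocyclopent-3-en-1-yl]-7-(triethylsilyloxy)hept-5-enoate
Conditions: Et3SiCl, imidazole, DMAP (cat.), CH2Cl2, 0 °C
Reagents that add atoms: chlorotriethylsilane, CC[Si](Cl)(CC)CC
Why: Standard silylation of the secondary alcohol removes the acidic proton, blocks retro-aldol cleavage and adds bulk on the C8 branch that is to screen one face of the ketone.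

**Step 6**
Reactants: 5 phenyl (2Z)-oct-2-en-1-yl sulfide; 10 methyl (5Z,7S)-7-[(1S,5R)-5-(tert-butyldimethylsilyloxy)-2-oxocyclopent-3-en-1-yl]-7-(triethylsilyloxy)hept-5-enoate
Product: 13 methyl (5Z,7S)-7-[(1S,2R,5R)-5-(tert-butyldimethylsilyloxy)-2-hydroxy-2-[(2Z)-oct-2-en-1-yl]cyclopent-3-en-1-yl]-7-(triethylsilyloxy)hept-5-enoate, via octenyllithium 11 (not isolated), via octenylcerium dichloride 12 (not isolated)
Conditions: lithium 4,4'-di-tert-butylbiphenylide (LiDBB, 2 equiv per 5), THF, −78 °C; CeCl3 (anhydrous), −78 °C; then 10, −78 °C; aq NH4Cl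
Reagents that add atoms: none
Why: Two-electron reductive cleavage of the carbon–sulfur bond of 5 gives allyllithium 11, transmetalation to CeCl3 gives allylcerium 12, and 12 adds 1,2 to the C12 carbonyl of 10 through its unsubstituted CH2 terminus, forming the C12–C13 bond and the fully substituted carbinol carbon with the whole carbon skeleton in place. The closest known reaction type is the carbonyl addition of substituted allylcerium reagents, which attack enals and ketones at the less substituted allyl terminus, within the general 1,2-addition of organocerium reagents to enolisable enones. No ring is closed; the cyclopentene ring C8–C12 is carried through intact. The new stereocentre C12 is set by the substrate: the C7-bearing branch on C8 sits directly on the attack path to one face of the nearly flat cyclopentenone, so the reagent should enter from the opposite face, anti to that branch, where the C9 silyloxy oxygen is one bond further from the carbonyl carbon. The step needs 1,2- over 1,4-addition and addition over enolisation, both expected from the oxophilic and weakly basic trivalent cerium reagent (important because the C8 hydrogen is flanked by two β-silyloxy groups), and it needs attack at the CH2 terminus, favoured by the bulky metal centre and the hindered α-branched ketone. It also needs the cis alkene to be kept, for which the reagent is made from the (Z)-sulfide and held at −78 °C, where such allylcerium reagents deliver cis alkenes and isomerise only on warming; the ketone should react ahead of the methyl ester at this temperature.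

**Step 7**
Reactants: 13 methyl (5Z,7S)-7-[(1S,2R,5R)-5-(tert-butyldimethylsilyloxy)-2-hydroxy-2-[(2Z)-oct-2-en-1-yl]cyclopent-3-en-1-yl]-7-(triethylsilyloxy)hept-5-enoate
Product: 14 methyl (5Z,7S)-7-[(1S,2R,5R)-5-(tert-butyldimethylsilyloxy)-2-hydroxy-2-[(2Z)-oct-2-en-1-yl]cyclopent-3-en-1-yl]-7-hydroxyhept-5-enoate
Conditions: PPTS (cat.), MeOH/CH2Cl2, 0 °C
Reagents that add atoms: none
Why: Mild acid-catalysed methanolysis cleaves a secondary triethylsilyl ether far faster than a secondary tert-butyldimethylsilyl ether, and the ester, the tertiary alcohol and both alkenes should persist.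

**Step 8**
Reactants: 14 methyl (5Z,7S)-7-[(1S,2R,5R)-5-(tert-butyldimethylsilyloxy)-2-hydroxy-2-[(2Z)-oct-2-en-1-yl]cyclopent-3-en-1-yl]-7-hydroxyhept-5-enoate
Product: 15 methyl (5Z,7S)-7-acetoxy-7-[(1S,2R,5R)-5-(tert-butyldimethylsilyloxy)-2-hydroxy-2-[(2Z)-oct-2-en-1-yl]cyclopent-3-en-1-yl]hept-5-enoate
Conditions: Ac2O, pyridine, DMAP (cat.), CH2Cl2, 0 °C
Reagents that add atoms: acetic anhydride, CC(=O)OC(C)=O
Why: Nucleophile-catalysed acylation takes the secondary C7 alcohol and leaves the hindered tertiary C12 alcohol, and because the molecule holds no ketone at this stage the acetate cannot be lost by β-elimination.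

**Step 9**
Reactants: 15 methyl (5Z,7S)-7-acetoxy-7-[(1S,2R,5R)-5-(tert-butyldimethylsilyloxy)-2-hydroxy-2-[(2Z)-oct-2-en-1-yl]cyclopent-3-en-1-yl]hept-5-enoate
Product: 16 methyl (5Z,7S)-7-acetoxy-7-[(1R,2R,5R)-2,5-dihydroxy-2-[(2Z)-oct-2-en-1-yl]cyclopent-3-en-1-yl]hept-5-enoate
Conditions: HF·pyridine, pyridine, THF, 0 to 20 °C
Reagents that add atoms: none
Why: Fluoride-driven desilylation under buffered, slightly acidic conditions should free the C9 alcohol without acetyl migration or ester cleavage.

**Step 10**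
Reactants: 16 methyl (5Z,7S)-7-acetoxy-7-[(1R,2R,5R)-2,5-dihydroxy-2-[(2Z)-oct-2-en-1-yl]cyclopent-3-en-1-yl]hept-5-enoate
Product: 17 methyl (5Z,7S)-7-acetoxy-7-[(1R,2R)-2-hydroxy-2-[(2Z)-oct-2-en-1-yl]-5-oxocyclopent-3-en-1-yl]hept-5-enoate
Conditions: MnO2 (activated, excess), CH2Cl2, 20 °C
Reagents that add atoms: none
Why: MnO2 oxidises only the secondary allylic C9 alcohol (the tertiary C12 alcohol has no carbinol hydrogen), which erases the auxiliary C9 stereocentre and unveils the 4-hydroxycyclopent-2-enone under base-free conditions that should leave C8 and the β-acetoxy group alone.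

**Step 11**
Reactants: 17 methyl (5Z,7S)-7-acetoxy-7-[(1R,2R)-2-hydroxy-2-[(2Z)-oct-2-en-1-yl]-5-oxocyclopent-3-en-1-yl]hept-5-enoate
Product: 18 methyl (5Z,7S)-7-acetoxy-7-[(1R,2S)-2-hydroxy-4-iodo-2-[(2Z)-oct-2-en-1-yl]-5-oxocyclopent-3-en-1-yl]hept-5-enoate
Conditions: I2, pyridine, CH2Cl2, 0 to 20 °C, dark; aq Na2S2O3
Reagents that add atoms: iodine, II
Why: Pyridine-mediated α-iodination of a cyclic enone (conjugate addition of the amine at C11, iodination of the enolate at C10, loss of pyridinium, an addition–elimination of the Baylis–Hillman type) should place iodine at C10 with a base weak enough to leave C8 and the acetate intact.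

**Compound list**
1 | methyl 7-hydroxyhept-5-ynoate | OCC#CCCCC(=O)OC | starting material
2 | methyl (5Z)-7-hydroxyhept-5-enoate | OC/C=C\CCCC(=O)OC | intermediate
3 | methyl (5Z)-7-oxohept-5-enoate | O=C/C=C\CCCC(=O)OC | intermediate
4 | (2Z)-oct-2-en-1-ol | CCCCC/C=C\CO | starting material
5 | phenyl (2Z)-oct-2-en-1-yl sulfide | CCCCC/C=C\CSc1ccccc1 | intermediate
6 | (4S)-4-(tert-butyldimethylsilyloxy)cyclopent-2-en-1-one | O=C1C=C[C@@H](O[Si](C)(C)C(C)(C)C)C1 | starting material
7 | lithium (3R)-3-(tert-butyldimethylsilyloxy)cyclopenta-1,4-dien-1-olate (lithium dienolate of 6) | [Li]OC1=C[C@H](O[Si](C)(C)C(C)(C)C)C=C1 | intermediate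
8 | triisopropoxytitanium (3R)-3-(tert-butyldimethylsilyloxy)cyclopenta-1,4-dien-1-olate (titanium dienolate of 6) | CC(C)O[Ti](OC(C)C)(OC(C)C)OC1=C[C@H](O[Si](C)(C)C(C)(C)C)C=C1 | intermediate
9 | methyl (5Z,7S)-7-[(1S,5R)-5-(tert-butyldimethylsilyloxy)-2-oxocyclopent-3-en-1-yl]-7-hydroxyhept-5-enoate (syn aldol, C8 branch trans to the C9 silyloxy group) | O=C1C=C[C@@H](O[Si](C)(C)C(C)(C)C)[C@@H]1[C@H](/C=C\CCCC(=O)OC)O | intermediate
10 | methyl (5Z,7S)-7-[(1S,5R)-5-(tert-butyldimethylsilyloxy)-2-oxocyclopent-3-en-1-yl]-7-(triethylsilyloxy)hept-5-enoate | O=C1C=C[C@@H](O[Si](C)(C)C(C)(C)C)[C@@H]1[C@H](/C=C\CCCC(=O)OC)O[Si](CC)(CC)CC | intermediate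
11 | (2Z)-oct-2-en-1-yllithium | [Li]C/C=C\CCCCC | intermediate
12 | dichloro[(2Z)-oct-2-en-1-yl]cerium | Cl[Ce](Cl)C/C=C\CCCCC | intermediate
13 | methyl (5Z,7S)-7-[(1S,2R,5R)-5-(tert-butyldimethylsilyloxy)-2-hydroxy-2-[(2Z)-oct-2-en-1-yl]cyclopent-3-en-1-yl]-7-(triethylsilyloxy)hept-5-enoate (octenyl trans to the C8 branch, cis to the C9 silyloxy group) | CCCCC/C=C\C[C@@]1(O)C=C[C@@H](O[Si](C)(C)C(C)(C)C)[C@@H]1[C@H](/C=C\CCCC(=O)OC)O[Si](CC)(CC)CC | intermediate
14 | methyl (5Z,7S)-7-[(1S,2R,5R)-5-(tert-butyldimethylsilyloxy)-2-hydroxy-2-[(2Z)-oct-2-en-1-yl]cyclopent-3-en-1-yl]-7-hydroxyhept-5-enoate | CCCCC/C=C\C[C@@]1(O)C=C[C@@H](O[Si](C)(C)C(C)(C)C)[C@@H]1[C@H](/C=C\CCCC(=O)OC)O | intermediate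
15 | methyl (5Z,7S)-7-acetoxy-7-[(1S,2R,5R)-5-(tert-butyldimethylsilyloxy)-2-hydroxy-2-[(2Z)-oct-2-en-1-yl]cyclopent-3-en-1-yl]hept-5-enoate | CCCCC/C=C\C[C@@]1(O)C=C[C@@H](O[Si](C)(C)C(C)(C)C)[C@@H]1[C@H](/C=C\CCCC(=O)OC)OC(C)=O | intermediate
16 | methyl (5Z,7S)-7-acetoxy-7-[(1R,2R,5R)-2,5-dihydroxy-2-[(2Z)-oct-2-en-1-yl]cyclopent-3-en-1-yl]hept-5-enoate | CCCCC/C=C\C[C@@]1(O)C=C[C@@H](O)[C@@H]1[C@H](/C=C\CCCC(=O)OC)OC(C)=O | intermediate
17 | methyl (5Z,7S)-7-acetoxy-7-[(1R,2R)-2-hydroxy-2-[(2Z)-oct-2-en-1-yl]-5-oxocyclopent-3-en-1-yl]hept-5-enoate | CCCCC/C=C\C[C@@]1(O)C=CC(=O)[C@@H]1[C@H](/C=C\CCCC(=O)OC)OC(C)=O | intermediate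
18 | methyl (5Z,7S)-7-acetoxy-7-[(1R,2S)-2-hydroxy-4-iodo-2-[(2Z)-oct-2-en-1-yl]-5-oxocyclopent-3-en-1-yl]hept-5-enoate | CCCCC/C=C\C[C@@]1(O)C=C(I)C(=O)[C@@H]1[C@H](/C=C\CCCC(=O)OC)OC(C)=O | target

**Step count**
Total steps: 11. Longest linear sequence: 10 steps (1, 2, 4, 5, 6, 7, 8, 9, 10, 11).

**Steps most likely to fail**

1. Step 6 (key step). What may go wrong: entry of the cerium reagent from the face syn to the C8 branch (the C9 silyloxy group lies on the wanted face), coupling through the substituted allyl terminus, or cis-to-trans isomerisation of the allyl reagent before it adds. Fallback: the order of the two carbon–carbon bond formations is inverted, so that the C12–C13 bond is made on a ring that carries only the directing silyloxy group. It sets out from sulfide 5 and aldehyde 3 and comes back at 17. Reagent 12, made from 5 as in step 6, is added (THF, −78 °C) to commercially available (4R)-4-(tert-butyldimethylsilyloxy)cyclopent-2-en-1-one F1, where entry anti to the silyloxy group is the expected course, to give the cis tertiary alcohol (1S,4R)-4-(tert-butyldimethylsilyloxy)-1-[(2Z)-oct-2-en-1-yl]cyclopent-2-en-1-ol F2. HF·pyridine should give (1S,4R)-1-[(2Z)-oct-2-en-1-yl]cyclopent-2-ene-1,4-diol F3, and MnO2 should give (4S)-4-hydroxy-4-[(2Z)-oct-2-en-1-yl]cyclopent-2-en-1-one F4. Et3SiOTf/2,6-lutidine gives the triethylsilyl ether of F4 F5. LiN(iPr)2 and then 3 at −78 °C (closed chair transition state of the ring-fixed enolate, anti aldol with respect to the C9 ketone, aldehyde entering anti to the carbon chain on C12) should give the C12 triethylsilyl ether of the C7 alcohol corresponding to 17 F6. Ac2O/pyridine at 0 °C gives the C12 triethylsilyl ether of 17 F7, and HF·pyridine returns 17.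

2. Step 4. What may go wrong: weak simple diastereoselection, with the closed chair transition state competing and giving the anti aldol (the C7 epimer), or cis-to-trans isomerisation of enal 3 before it is consumed. Fallback: C7 is corrected later by inversion instead of being set in the aldol. It sets out from 6 and 3 and comes back at 15. The plain lithium enolate 7 (LiN(iPr)2, THF, −78 °C, no titanium) and 3 should give the anti aldol, the C7 epimer of 9 F8. Silylation as in step 5 gives the C7 epimer of 10 F9, the addition of step 6 gives the C7 epimer of 13 F10, and PPTS/MeOH gives the C7 epimer of 14 F11. Mitsunobu reaction of this diol with acetic acid (PPh3, diisopropyl azodicarboxylate, AcOH, THF, 0 °C) inverts the secondary allylic C7 alcohol and installs the acetate in the same operation, giving 15.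

3. Step 11. What may go wrong: iodoetherification of the C14=C15 alkene by the free C12 hydroxyl, pyridine-promoted loss of acetic acid across C7–C8 or epimerisation at C8, while the wanted addition of pyridine at the hindered C11 is slow. Fallback: a temporary protecting group is placed on the participating hydroxyl before the halogen is introduced. It sets out from 17 and comes back at 18. N-(Trimethylsilyl)imidazole in CH2Cl2 gives the C12 trimethylsilyl ether of 17 F12, I2/pyridine in CH2Cl2 gives the C12 trimethylsilyl ether of 18 F13, and PPTS in MeOH at 0 °C removes the silyl group to give 18.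

**Further compounds**
F1 | step 6 | (4R)-4-(tert-butyldimethylsilyloxy)cyclopent-2-en-1-one (bought) | O=C1C=C[C@H](O[Si](C)(C)C(C)(C)C)C1
F2 | step 6 | (1S,4R)-4-(tert-butyldimethylsilyloxy)-1-[(2Z)-oct-2-en-1-yl]cyclopent-2-en-1-ol | CCCCC/C=C\C[C@@]1(O)C=C[C@H](O[Si](C)(C)C(C)(C)C)C1
F3 | step 6 | (1S,4R)-1-[(2Z)-oct-2-en-1-yl]cyclopent-2-ene-1,4-diol | CCCCC/C=C\C[C@@]1(O)C=C[C@H](O)C1
F4 | step 6 | (4S)-4-hydroxy-4-[(2Z)-oct-2-en-1-yl]cyclopent-2-en-1-one | CCCCC/C=C\C[C@@]1(O)C=CC(=O)C1
F5 | step 6 | (4S)-4-[(2Z)-oct-2-en-1-yl]-4-(triethylsilyloxy)cyclopent-2-en-1-one | CCCCC/C=C\C[C@@]1(O[Si](CC)(CC)CC)C=CC(=O)C1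
F6 | step 6 | methyl (5Z,7S)-7-hydroxy-7-[(1R,2R)-2-[(2Z)-oct-2-en-1-yl]-5-oxo-2-(triethylsilyloxy)cyclopent-3-en-1-yl]hept-5-enoate | CCCCC/C=C\C[C@@]1(O[Si](CC)(CC)CC)C=CC(=O)[C@@H]1[C@H](/C=C\CCCC(=O)OC)O
F7 | step 6 | methyl (5Z,7S)-7-acetoxy-7-[(1R,2R)-2-[(2Z)-oct-2-en-1-yl]-5-oxo-2-(triethylsilyloxy)cyclopent-3-en-1-yl]hept-5-enoate | CCCCC/C=C\C[C@@]1(O[Si](CC)(CC)CC)C=CC(=O)[C@@H]1[C@H](/C=C\CCCC(=O)OC)OC(C)=O
F8 | step 4 | C7 epimer of 9 (anti aldol, 7R) | O=C1C=C[C@@H](O[Si](C)(C)C(C)(C)C)[C@@H]1[C@@H](/C=C\CCCC(=O)OC)O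
F9 | step 4 | C7 epimer of 10 (7R) | O=C1C=C[C@@H](O[Si](C)(C)C(C)(C)C)[C@@H]1[C@@H](/C=C\CCCC(=O)OC)O[Si](CC)(CC)CC
F10 | step 4 | C7 epimer of 13 (7R) | CCCCC/C=C\C[C@@]1(O)C=C[C@@H](O[Si](C)(C)C(C)(C)C)[C@@H]1[C@@H](/C=C\CCCC(=O)OC)O[Si](CC)(CC)CC
F11 | step 4 | C7 epimer of 14 (7R) | CCCCC/C=C\C[C@@]1(O)C=C[C@@H](O[Si](C)(C)C(C)(C)C)[C@@H]1[C@@H](/C=C\CCCC(=O)OC)O
F12 | step 11 | C12 trimethylsilyl ether of 17 | CCCCC/C=C\C[C@@]1(O[Si](C)(C)C)C=CC(=O)[C@@H]1[C@H](/C=C\CCCC(=O)OC)OC(C)=O
F13 | step 11 | C12 trimethylsilyl ether of 18 | CCCCC/C=C\C[C@@]1(O[Si](C)(C)C)C=C(I)C(=O)[C@@H]1[C@H](/C=C\CCCC(=O)OC)OC(C)=O
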